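**Strategy.** The plan rests on cutting the cyclohexenone ring at C4–C5 and C8–C9, which turns it into a 2-silyloxydiene and the C4=C9 enone alkene of a cycloheptadienone. C4 and C9 are adjacent atoms shared by the six- and seven-membered rings, with C4 β to the C10 carbon that must later carry a nucleofuge. One catalytic enantioselective Diels–Alder step therefore builds the six-membered ring cis-fused to the seven-membered ring, sets the C4 quaternary centre and C9, and leaves a C10 ketone (for cyclobutane closure C5–C10) and a C6 silyl enol ether (for the C7=C8 enone). Its precursors are achiral 3,7,7-trimethylcyclohepta-2,5-dien-1-one and (E)-2-(triisopropylsilyloxy)penta-1,3-diene.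

Key step: step 7

Atom labels used throughout: C1 carries the angelate oxygen, C2 the 2-methylbutanoate oxygen, C3 is CH2, C4 the methyl-bearing quaternary carbon, C5 the CH between C4 and the ketone, C6 the ketone carbon, C7=C8 the enone alkene (methyl on C8), C9 the CH bonded to C4, C8 and C10, C10 the CH bonded to C5, C9 and C11, C11 the C(CH3)2 carbon. Descriptors at C4, C8 and C9 change between some intermediates only because substituent priorities change.

Assumption: the oxazaborolidinium ion derived from (R)-α,α-diphenylprolinol is taken as the antipode that leaves the C4-Re/C9-Re face of dienone 10 open (carbonyl bound syn to C9–H); if the sense of induction is the opposite one, the (S)-derived catalyst is used with nothing else changed.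

**Step 1**
Reactants: 1 2,2-dimethylbut-3-enoic acid
Product: 3 N-methoxy-N,2,2-trimethylbut-3-enamide, via 2,2-dimethylbut-3-enoyl chloride 2 (not isolated)
Conditions: (COCl)2, cat. DMF, CH2Cl2, 0 → 25 °C; then MeNHOMe·HCl, Et3N, CH2Cl2, 0 °C
Reagents that add atoms: N,O-dimethylhydroxylamine hydrochloride, CNOC.Cl; oxalyl chloride, ClC(=O)C(=O)Cl (chlorine in intermediate 2 only)
Why: Acid chloride formation followed by amidation is the standard entry to Weinreb amides of α-quaternary acids, whose hindered carbonyl is best acylated as the chloride; no stereocentre is involved.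

**Step 2**
Reactants: 3 N-methoxy-N,2,2-trimethylbut-3-enamide; 4 prop-1-ynylmagnesium bromide
Product: 6 3,3-dimethylhept-1-en-5-yn-4-one, via magnesium hemiaminal chelate 5 (not isolated)
Conditions: THF, 0 → 25 °C; then cold aq. NH4Cl
Reagents that add atoms: none
Why: Weinreb ketone synthesis, in which the alkynyl Grignard reagent adds only once because the magnesium chelate 5 survives until the quench, which then releases the ynone.

**Step 3**
Reactants: 6 3,3-dimethylhept-1-en-5-yn-4-one
Product: 7 (Z)-6-iodo-3,3-dimethylhepta-1,5-dien-4-one (iodine cis to the acyl group)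
Conditions: NaI, AcOH, 25 °C
Reagents that add atoms: sodium iodide, [Na+].[I-]
Why: Conjugate hydroiodination of an ynone, in which iodide adds to the β-carbon and the allenol is protonated anti to iodine, so the (Z)-β-iodoenone should form under kinetic control while the isolated vinyl group is untouched.

**Step 4**
Reactants: 7 (Z)-6-iodo-3,3-dimethylhepta-1,5-dien-4-one; 8 allyltributylstannane
Product: 9 (5Z)-3,3,6-trimethylnona-1,5,8-trien-4-one (allyl group cis to the acyl group)
Conditions: Pd2(dba)3 (2.5 mol %), AsPh3 (10 mol %), NMP, 25 °C
Reagents that add atoms: none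
Why: Stille cross-coupling of an alkenyl iodide proceeds with retention of alkene geometry, so the allyl group takes the place of iodine cis to the acyl group, and the neutral conditions should leave the skipped diene unisomerised.

**Step 5**
Reactants: 9 (5Z)-3,3,6-trimethylnona-1,5,8-trien-4-one
Product: 10 3,7,7-trimethylcyclohepta-2,5-dien-1-one
Conditions: second-generation Grubbs catalyst (H2IMes)(PCy3)Cl2Ru=CHPh (5 mol %), 1,4-benzoquinone (10 mol %), CH2Cl2 (0.01 M), 40 °C
Reagents that add atoms: none
Why: Ring-closing metathesis between the two monosubstituted alkenes (the trisubstituted enone alkene is inert) releases ethylene and closes the seven-membered ring, whose new C1=C2 bond is necessarily cis.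

**Step 6**
Reactants: 11 (E)-pent-3-en-2-one
Product: 13 (E)-2-(triisopropylsilyloxy)penta-1,3-diene, via lithium (E)-penta-1,3-dien-2-olate 12 (not isolated)
Conditions: LiN(i-Pr)2 (LDA), THF, −78 °C; then TIPSOTf, −78 → 0 °C
Reagents that add atoms: triisopropylsilyl trifluoromethanesulfonate, CC(C)[Si](C(C)C)(C(C)C)OS(=O)(=O)C(F)(F)F; lithium diisopropylamide, [Li+].CC(C)[N-]C(C)C (lithium in intermediate 12 only)
Why: Kinetic deprotonation of the methyl ketone at its methyl group gives the cross-conjugated lithium enolate, which is O-silylated by the silyl triflate with the (E)-alkene unchanged (kinetic enolate silylation).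

**Step 7**
Reactants: 10 3,7,7-trimethylcyclohepta-2,5-dien-1-one; 13 (E)-2-(triisopropylsilyloxy)penta-1,3-diene
Product: 14 cis-fused TIPS enol ether ketone: six-membered ring C4(CH3)–C5H2–C6(OTIPS)=C7H–C8H(CH3)–C9H fused at C4–C9 to the seven-membered ring C4–C3H2–C2H=C1H–C11(CH3)2–C10(=O)–C9; C4 S, C8 R, C9 R (C4 methyl and C9–H cis, C8 methyl cis to C10)
Conditions: (R)-3,3-diphenyl-1-(2-methylphenyl)tetrahydro-1H,3H-pyrrolo[1,2-c][1,3,2]oxazaborole (20 mol %), Tf2NH (16 mol %), 13 (2 equiv), CH2Cl2, −40 → −20 °C
Reagents that add atoms: none
Why: Proposed new method: the oxazaborolidinium ion binds the C10 carbonyl at the lone pair syn to C9–H (the C11 quaternary carbon blocks the other), lowers the enone LUMO, and the diene terminus with the largest HOMO coefficient (C5, the CH2 of the silyl enol ether) bonds to the β-carbon C4 while C8 bonds to C9 in a concerted but strongly asynchronous [4+2] addition (Mukaiyama–Michael then Michael closure at the stepwise limit, same adduct). The closest known reaction types are the oxazaborolidinium-catalysed enantioselective Diels–Alder of 2-silyloxydienes with cyclic enones and the achiral Lewis acid-promoted Diels–Alder of β-methylcycloalkenones; their union on a β,β-disubstituted cycloheptadienone is the untested part. The six-membered ring C4–C5–C6–C7–C8–C9 closes by suprafacial cycloaddition (6-endo-trig Michael closure at the stepwise limit) onto a ring-constrained cis alkene, so the C4 methyl and C9–H must end cis and the new ring is cis-fused to the seven-membered ring. C4 (S) and C9 (R) are set together by the catalyst, which must leave the C4-Re/C9-Re face of the enone open; C8 (R, methyl cis to C10) follows from the endo transition state of the (E)-diene and is removed in step 9. Regiochemistry is secured twice by the diene (C6 silyloxy "para" and C8 methyl "ortho" to the C10 carbonyl branch), chemoselectivity for C4=C9 over the isolated C1=C2 alkene by conjugation to the bound ketone, and the bulky TIPS group should suppress silyl transfer to triflimide, which would otherwise start an achiral silyl-cation background reaction.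

**Step 8**
Reactants: 14 cis-fused TIPS enol ether ketone
Product: 15 C10 alcohol of 14 with the hydroxyl syn to C9–H and anti to C4 (C4 S, C8 S, C9 R, C10 S)
Conditions: Li (4 equiv), NH3(l)/THF, t-BuOH (2.2 equiv), −78 °C; solid NH4Cl
Reagents that add atoms: none
Why: Dissolving-metal reduction of a hindered ketone, in which electron transfer is insensitive to the shielding of C10 and the C10 carbanion should be protonated in its more stable pyramidal form, with oxygen on the outer side of the axial C10 branch (syn to C9–H) and not over the six-membered ring, giving the thermodynamic epimer; the silyl enol ether and the isolated alkene are inert.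

**Step 9**
Reactants: 15 C10 alcohol
Product: 16 enone alcohol: C6 ketone, C7=C8 with methyl on C8, C10 hydroxyl, C1=C2 alkene (C4 S, C9 S, C10 S)
Conditions: Pd(OAc)2 (1.1 equiv), MeCN, 40 °C
Reagents that add atoms: none
Why: Saegusa–Ito oxidation, in which divalent palladium palladates C7 of the silyl enol ether and β-hydride elimination of the only β-hydrogen (C8–H) gives the C7=C8 enone and zerovalent palladium, erasing the C8 stereocentre while the hindered alcohol and the C1=C2 alkene are spectators.

**Step 10**
Reactants: 16 enone alcohol
Product: 17 epoxy alcohol: 16 with a C1–C2 epoxide on the face of the seven-membered ring that carries the C10 hydroxyl (C1 S, C2 R, C4 S, C9 S, C10 S)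
Conditions: VO(acac)2 (10 mol %), t-BuOOH (1.5 equiv, in decane), CH2Cl2, 0 → 25 °C
Reagents that add atoms: tert-butyl hydroperoxide, CC(C)(C)OO
Why: Vanadium-catalysed hydroxyl-directed epoxidation of a homoallylic alcohol, in which the C10 vanadate ester should deliver the peroxide oxygen to the C1=C2 face syn to the C10 oxygen (reached in the ring conformer with C10 equatorial on the six-membered ring), while the electron-poor enone alkene does not react.

**Step 11**
Reactants: 17 epoxy alcohol
Product: 18 C10 methanesulfonate of 17 (C1 S, C2 R, C4 S, C9 S, C10 S)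
Conditions: MsCl, Et3N, CH2Cl2, 0 °C
Reagents that add atoms: methanesulfonyl chloride, CS(=O)(=O)Cl
Why: Sulfonylation through sulfene works on hindered secondary alcohols and proceeds with retention at C10, the epoxide and enone being stable to the conditions.

**Step 12**
Reactants: 18 C10 methanesulfonate
Product: 20 tricyclic epoxy enone with the new C5–C10 bond (cyclobutane C4–C5–C10–C9; C1 S, C2 R, C4 R, C5 R, C9 R, C10 S), via lithium C5 dienolate 19 (not isolated)
Conditions: LiN(i-Pr)2 (1.2 equiv), THF, −78 °C; then DMPU, −78 → 0 °C
Reagents that add atoms: lithium diisopropylamide, [Li+].CC(C)[N-]C(C)C (lithium in intermediate 19 only)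
Why: Intramolecular enolate alkylation (4-exo-tet), in which kinetic deprotonation of the enone at C5 gives the cross-conjugated dienolate whose C5 lies under the axial C10 branch and displaces the outward-pointing mesylate with inversion, as in the established closures of bicyclo[3.1.1]heptanones from keto sulfonates; the configurations at C5 and C10 are dictated by the ring system.

**Step 13**
Reactants: 20 tricyclic epoxy enone; 21 (S)-2-methylbutanoic acid
Product: 22 C1 alcohol C2 (S)-2-methylbutanoate, oxygens trans (C1 S, C2 S, C4 R, C5 R, C9 R, C10 S)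
Conditions: 21 (8 equiv), Cs2CO3 (0.5 equiv), DMF, 90 °C
Reagents that add atoms: none
Why: Carboxylate opening of an epoxide (SN2), in which the caesium carboxylate formed in the flask attacks C2, remote from the C11 quaternary carbon that blocks C1, anti to the epoxide oxygen, giving inversion at C2 and retention at C1; the weakly basic buffer should not epimerise the α-stereocentre of the acid.

**Step 14**
Reactants: 22 C1 alcohol C2 (S)-2-methylbutanoate; 23 angelic acid
Product: 25 target CNP0323606.1 (C1 angelate, C2 (S)-2-methylbutanoate; C1 S, C2 S, C4 R, C5 R, C9 R, C10 S), via angelic 2,4,6-trichlorobenzoic anhydride 24 (not isolated)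
Conditions: 23, 2,4,6-Cl3C6H2COCl, Et3N, toluene, 25 °C; then 22, toluene, 80 °C
Reagents that add atoms: 2,4,6-trichlorobenzoyl chloride, O=C(Cl)c1c(Cl)cc(Cl)cc1Cl (aroyl group in intermediate 24 only)
Why: Yamaguchi-type esterification through the mixed anhydride without a nucleophilic catalyst is the established way to acylate hindered alcohols with angelic acid without (Z)→(E) isomerisation to the tiglate; no stereocentre is touched.

**Compound list**
1 | 2,2-dimethylbut-3-enoic acid | C=CC(C)(C)C(=O)O | starting material
2 | 2,2-dimethylbut-3-enoyl chloride | C=CC(C)(C)C(=O)Cl | intermediate (not isolated)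
3 | N-methoxy-N,2,2-trimethylbut-3-enamide | C=CC(C)(C)C(=O)N(C)OC | intermediate
4 | prop-1-ynylmagnesium bromide | CC#C[Mg]Br | starting material
5 | magnesium hemiaminal chelate | C=CC(C)(C)C(O[Mg]Br)(C#CC)N(C)OC | intermediate (not isolated)
6 | 3,3-dimethylhept-1-en-5-yn-4-one | C=CC(C)(C)C(=O)C#CC | intermediate
7 | (Z)-6-iodo-3,3-dimethylhepta-1,5-dien-4-one | C=CC(C)(C)C(=O)/C=C(\I)C | intermediate
8 | allyltributylstannane | C=CC[Sn](CCCC)(CCCC)CCCC | starting material
9 | (5Z)-3,3,6-trimethylnona-1,5,8-trien-4-one | C=CC(C)(C)C(=O)/C=C(\CC=C)C | intermediate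
10 | 3,7,7-trimethylcyclohepta-2,5-dien-1-one | CC1=CC(=O)C(C)(C)C=CC1 | intermediate
11 | (E)-pent-3-en-2-one | C/C=C/C(C)=O | starting material
12 | lithium (E)-penta-1,3-dien-2-olate | [Li]OC(=C)/C=C/C | intermediate (not isolated)
13 | (E)-2-(triisopropylsilyloxy)penta-1,3-diene | C=C(O[Si](C(C)C)(C(C)C)C(C)C)/C=C/C | intermediate
14 | cis-fused TIPS enol ether ketone (C4 S, C8 R, C9 R) | C1=CC[C@@]2(C)CC(O[Si](C(C)C)(C(C)C)C(C)C)=C[C@@H](C)[C@H]2C(=O)C1(C)C | intermediate
15 | C10 alcohol of 14, hydroxyl syn to C9–H (C4 S, C8 S, C9 R, C10 S) | C1=CC[C@@]2(C)CC(O[Si](C(C)C)(C(C)C)C(C)C)=C[C@@H](C)[C@H]2[C@H](O)C1(C)C | intermediate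
16 | enone alcohol (C4 S, C9 S, C10 S) | C1=CC[C@@]2(C)CC(=O)C=C(C)[C@H]2[C@H](O)C1(C)C | intermediate
17 | epoxy alcohol, epoxide cis to the C10 hydroxyl (C1 S, C2 R, C4 S, C9 S, C10 S) | O1[C@@H]2[C@H]1C[C@@]3(C)CC(=O)C=C(C)[C@H]3[C@H](O)C2(C)C | intermediate
18 | C10 methanesulfonate of 17 | O1[C@@H]2[C@H]1C[C@@]3(C)CC(=O)C=C(C)[C@H]3[C@H](OS(C)(=O)=O)C2(C)C | intermediate
19 | lithium C5 dienolate of 18 | O1[C@@H]2[C@H]1C[C@@]3(C)C=C(O[Li])C=C(C)[C@H]3[C@H](OS(C)(=O)=O)C2(C)C | intermediate (not isolated)
20 | tricyclic epoxy enone (C1 S, C2 R, C4 R, C5 R, C9 R, C10 S) | O1[C@@H]2[C@H]1C[C@@]3(C)[C@@H]4C(=O)C=C(C)[C@H]3[C@@H]4C2(C)C | intermediate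
21 | (S)-2-methylbutanoic acid | CC[C@H](C)C(=O)O | starting material
22 | C1 alcohol C2 (S)-2-methylbutanoate (C1 S, C2 S, C4 R, C5 R, C9 R, C10 S) | O[C@@H]1[C@@H](OC(=O)[C@@H](C)CC)C[C@@]2(C)[C@@H]3C(=O)C=C(C)[C@H]2[C@@H]3C1(C)C | intermediate
23 | angelic acid, (Z)-2-methylbut-2-enoic acid | C/C=C(/C)C(=O)O | starting material
24 | angelic 2,4,6-trichlorobenzoic anhydride | C/C=C(/C)C(=O)OC(=O)c1c(Cl)cc(Cl)cc1Cl | intermediate (not isolated)
25 | CNP0323606.1 | C/C=C(/C)C(=O)O[C@@H]1[C@@H](OC(=O)[C@@H](C)CC)C[C@@]2(C)[C@@H]3C(=O)C=C(C)[C@H]2[C@@H]3C1(C)C | target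

**Totals.** 14 steps in all; longest linear sequence 13 steps (steps 1–5 and 7–14), with step 6 as a one-step side branch.

**Steps most likely to fail**

Step 7. The cycloaddition may be too slow at the β,β-disubstituted enone. Silyl transfer or a stepwise Michael pathway may erode enantioselectivity, and acid may move the C1=C2 bond into conjugation. The fallback sets out from 10 and 13 and returns at 14. The cycloaddition is run racemically with a stoichiometric achiral Lewis acid known to force hindered silyloxydienes onto β-methylcycloalkenones (AlBr3/AlMe3 5:1, toluene/CH2Cl2, −5 °C). This gives 14 together with the enantiomeric adduct F1. Preparative chromatography on a chiral stationary phase then delivers 14, and F1 is discarded.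

Step 12. After deprotonation at C5, proton transfer to the extended dienolate and β-elimination of methanesulfonate across C9–C10 may outrun C-alkylation, or displacement at the hindered C10 may simply not occur. The fallback sets out from 18 and returns at 20. The kinetic C5 enolate of 18 is first sulfenylated (LiN(i-Pr)2, THF, −78 °C; PhSO2SPh) to the C5-phenylthio mesylate F2. Its C5–H is then the only readily ionised position, so Cs2CO3 in DMF at 25–60 °C generates the sulfur-stabilised enolate under equilibrium conditions without touching C9–H. This closes the C5–C10 bond to the C5-phenylthio tricyclic epoxy enone F3. Radical desulfurisation (Bu3SnH, AIBN, toluene, 90 °C) then gives 20.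

Step 8. Protonation of the C10 carbanion may occur under kinetic rather than thermodynamic control. That would give the C10 epimer, which breaks both the relay to the C1–C2 epoxide and the anti alignment needed in step 12. The fallback sets out from 14 and returns at 15. The C10-epimeric alcohol F4 formed from 14 is equilibrated instead of being re-made. Al(O-i-Pr)3 with catalytic acetone in i-PrOH/toluene at reflux (Meerwein–Ponndorf–Verley/Oppenauer hydride exchange through ketone 14) should drain F4 into the more stable epimer 15.

**Further compounds**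
F1 | step 7 | enantiomeric adduct (ent-14) | C1=CC[C@]2(C)CC(O[Si](C(C)C)(C(C)C)C(C)C)=C[C@H](C)[C@@H]2C(=O)C1(C)C
F2 | step 12 | C5-phenylthio mesylate (C5 epimer mixture) | O1[C@@H]2[C@H]1C[C@@]3(C)C(Sc4ccccc4)C(=O)C=C(C)[C@H]3[C@H](OS(C)(=O)=O)C2(C)C
F3 | step 12 | C5-phenylthio tricyclic epoxy enone | O1[C@@H]2[C@H]1C[C@@]3(C)[C@]4(Sc5ccccc5)C(=O)C=C(C)[C@H]3[C@@H]4C2(C)C
F4 | step 8 | C10-epimeric alcohol (C10 R) | C1=CC[C@@]2(C)CC(O[Si](C(C)C)(C(C)C)C(C)C)=C[C@@H](C)[C@H]2[C@@H](O)C1(C)C
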